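The 5-oxooxolane ring (ring A: O1, quaternary C2, C3H2, C4H2, carbonyl C5) is read as ketone plus ethylene plus carbon monoxide. C2 carries a carboxyl group, so it is the ketone carbon of an α-keto ester; C3–C4 is ethylene and C5 is CO. A Ru3(CO)12-catalysed [2+2+1] carbonylative cycloaddition joins the three components on an open-chain α-keto ester, making the C2–C3 and C4–C5 bonds and the lactone C–O bond in one operation. The adjacent stereocentre, set by an enamine-catalysed glyoxylate aldol and carrying the future carboxyl as a bulky diethyl acetal, directs the new quaternary centre. D-Malic acid is attached last through its O-trifluoroacetyl anhydride.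

Key step: step 5

Remark: the hydroxyl-bearing diarylprolinol catalyst is assumed to follow proline-type facial selectivity in the glyoxylate aldol; the carbinol configuration of the aldol adduct is erased in step 4.

Step 1
Reactants: 1 dodecane-1,12-diol
Product: 2 12-hydroxydodecyl benzoate
Conditions: BzCl (1.0 equiv), 1 (3 equiv), pyridine, THF, 0 °C → rt
Reagents that add atoms: benzoyl chloride O=C(Cl)c1ccccc1
Why: Statistical mono-O-benzoylation of a symmetrical diol used in excess (nucleophilic acyl substitution) should give the mono-benzoate, a group that survives the acidic, oxidative and hot neutral steps and is removed in the later saponification.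

Step 2
Reactants: 2 12-hydroxydodecyl benzoate
Product: 3 12-oxododecyl benzoate
Conditions: TEMPO (10 mol%), PhI(OAc)2 (1.1 equiv), CH2Cl2, rt
Reagents that add atoms: none
Why: TEMPO/oxoammonium oxidation of a primary alcohol stops cleanly at the aldehyde and leaves the benzoate untouched.

Step 3
Reactants: 3 12-oxododecyl benzoate; 4 ethyl glyoxylate
Product: 6 ethyl (2R,3S)-13-(benzoyloxy)-3-(diethoxymethyl)-2-hydroxytridecanoate, via anti-aldol hydroxy aldehyde 5 (not isolated)
Conditions: (S)-α,α-bis[3,5-bis(trifluoromethyl)phenyl]pyrrolidin-2-ylmethanol (10 mol%), ethyl glyoxylate (polymer form in toluene), H2O (3 equiv), MeCN, rt; then HC(OEt)3, TsOH·H2O (catalytic), EtOH, rt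
Reagents that add atoms: triethyl orthoformate CCOC(OCC)OCC
Why: In this enamine-catalysed cross-aldol reaction the catalyst hydroxyl hydrogen-bonds the glyoxylate and delivers it to the E-enamine face syn to the carbinol arm (proline-type topicity), which should set the (3S) centre, and the labile β-hydroxy aldehyde 5 is trapped in the same flask by acid-catalysed acetalisation.

Step 4
Reactants: 6 ethyl (2R,3S)-13-(benzoyloxy)-3-(diethoxymethyl)-2-hydroxytridecanoate
Product: 7 ethyl (3R)-13-(benzoyloxy)-3-(diethoxymethyl)-2-oxotridecanoate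
Conditions: Dess–Martin periodinane, pyridine, CH2Cl2, 0 °C → rt
Reagents that add atoms: none
Why: Dess–Martin oxidation of the α-hydroxy ester under buffered, non-enolising conditions should give the α-keto ester with the acetal and the adjacent stereocentre intact (its descriptor becomes R by a change of priority only), and both carbinol epimers converge.

Step 5
Reactants: 7 ethyl (3R)-13-(benzoyloxy)-3-(diethoxymethyl)-2-oxotridecanoate; 8 ethylene; 9 carbon monoxide
Product: 10 ethyl (2R)-2-[(1S)-11-(benzoyloxy)-1-(diethoxymethyl)undecyl]-5-oxooxolane-2-carboxylate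
Conditions: Ru3(CO)12 (2.5 mol%), P(4-CF3C6H4)3 (7.5 mol%), ethylene (3 atm), CO (5 atm), toluene, 160 °C, 20 h, autoclave
Reagents that add atoms: none
Why: The s-cis 1,2-dicarbonyl unit of 7 chelates a zerovalent ruthenium carbonyl fragment, the bound ketone and ethylene undergo oxidative cyclisation to a five-membered oxaruthenacycle (new bond from the ketone carbon to CH2), CO inserts into the Ru–CH2 bond (new CH2–C(=O) bond) and C–O reductive elimination releases the lactone and the catalyst. This is the known ruthenium-catalysed intermolecular [2+2+1] carbonylative cycloaddition of α-keto esters with ethylene and CO, a hetero-Pauson–Khand-type reaction. Ring A is closed by [2+2+1] assembly from the ketone C=O (two atoms), ethylene (two atoms) and CO (one atom), the last bond being the acyl C–O reductive elimination within the metallacycle. The new quaternary centre is controlled by the neighbouring (3R) centre: in the chelate the C3–H lies in the dicarbonyl plane beside the ester (allylic strain), the bulky σ-acceptor diethoxymethyl group stands perpendicular, and metal plus ethylene should add to the ketone face anti to it (Felkin–Anh-type 1,2-induction), which gives the (2R) lactone. The step needs chemoselectivity for the ketone over the ester, benzoate and acetal, secured because only the chelating α-keto carbonyl is activated, and configurational integrity at C3, which the neutral aprotic medium and the acetal (no second carbonyl flanking the C–H) should secure.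

Step 6
Reactants: 10 ethyl (2R)-2-[(1S)-11-(benzoyloxy)-1-(diethoxymethyl)undecyl]-5-oxooxolane-2-carboxylate
Product: 12 (2S)-12-(benzoyloxy)-2-[(2R)-2-(ethoxycarbonyl)-5-oxooxolan-2-yl]dodecanoic acid, via aldehyde 11 (not isolated)
Conditions: TFA/H2O/CH2Cl2, 0 °C → rt, evaporate; then NaClO2, NaH2PO4, 2-methyl-2-butene, t-BuOH/H2O, 0 °C → rt
Reagents that add atoms: water O; sodium chlorite [Na+].[O-]Cl=O
Why: Aqueous acid hydrolyses the acyclic acetal and the hindered aldehyde is oxidised at once by the Pinnick oxidation, whose buffered acidic medium should not epimerise the α-centre or trigger β-elimination, so the second carboxyl is revealed with the (S) centre kept.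

Step 7
Reactants: 12 (2S)-12-(benzoyloxy)-2-[(2R)-2-(ethoxycarbonyl)-5-oxooxolan-2-yl]dodecanoic acid
Product: 14 (2R)-2-[(1S)-1-carboxy-11-hydroxyundecyl]-5-oxooxolane-2-carboxylic acid, via ring-opened trilithium tricarboxylate 13 (not isolated)
Conditions: LiOH (6 equiv), THF/H2O, rt; then 2 M HCl to pH 1, 40 °C
Reagents that add atoms: lithium hydroxide [Li+].[OH-]
Why: Saponification cleaves the ethyl ester and the benzoate and opens the lactone to the tricarboxylate 13, whose α-hydrogen next to a carboxylate is not acidic enough to epimerise, and acidification should reclose the only strain-free ring by lactonisation of the γ-hydroxy acid.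

Step 8
Reactants: 15 D-malic acid, (2R)-2-hydroxybutanedioic acid
Product: 16 (3R)-2,5-dioxooxolan-3-yl trifluoroacetate
Conditions: (CF3CO)2O (neat, excess), 0 °C → rt; evaporate
Reagents that add atoms: trifluoroacetic anhydride O=C(OC(=O)C(F)(F)F)C(F)(F)F
Why: Trifluoroacetic anhydride acylates the hydroxyl group and cyclodehydrates the 1,4-diacid to the five-membered anhydride through a mixed anhydride, without touching the stereocentre.

Step 9
Reactants: 14 (2R)-2-[(1S)-1-carboxy-11-hydroxyundecyl]-5-oxooxolane-2-carboxylic acid; 16 (3R)-2,5-dioxooxolan-3-yl trifluoroacetate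
Product: 18 (2R)-2-[(1S)-1-carboxy-11-{[(2R)-3-carboxy-2-hydroxypropanoyl]oxy}undecyl]-5-oxooxolane-2-carboxylic acid, via O-trifluoroacetyl ester 17 (not isolated)
Conditions: 16 (3 equiv), THF, rt → 40 °C; then H2O, rt; reversed-phase chromatography
Reagents that add atoms: none
Why: In this alcoholysis of an unsymmetrical cyclic anhydride the primary alcohol of 14 should attack the carbonyl next to the electron-withdrawing trifluoroacetoxy group, giving the 1-ester with the 4-carboxyl free while the base-free carboxylic acids of 14 stay inert, and water then cleaves the labile trifluoroacetate to the target.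

Compound list
1 | dodecane-1,12-diol | OCCCCCCCCCCCCO | starting material
2 | 12-hydroxydodecyl benzoate | O=C(OCCCCCCCCCCCCO)c1ccccc1 | intermediate
3 | 12-oxododecyl benzoate | O=C(OCCCCCCCCCCCC=O)c1ccccc1 | intermediate
4 | ethyl glyoxylate | O=CC(=O)OCC | starting material
5 | ethyl (2R,3S)-13-(benzoyloxy)-3-formyl-2-hydroxytridecanoate | O=C(OCCCCCCCCCC[C@H](C=O)[C@@H](O)C(=O)OCC)c1ccccc1 | intermediate
6 | ethyl (2R,3S)-13-(benzoyloxy)-3-(diethoxymethyl)-2-hydroxytridecanoate | O=C(OCCCCCCCCCC[C@H](C(OCC)OCC)[C@@H](O)C(=O)OCC)c1ccccc1 | intermediate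
7 | ethyl (3R)-13-(benzoyloxy)-3-(diethoxymethyl)-2-oxotridecanoate | O=C(OCCCCCCCCCC[C@H](C(OCC)OCC)C(=O)C(=O)OCC)c1ccccc1 | intermediate
8 | ethylene | C=C | starting material
9 | carbon monoxide | [C-]#[O+] | starting material
10 | ethyl (2R)-2-[(1S)-11-(benzoyloxy)-1-(diethoxymethyl)undecyl]-5-oxooxolane-2-carboxylate | O=C(OCCCCCCCCCC[C@H](C(OCC)OCC)[C@@]1(C(=O)OCC)CCC(=O)O1)c1ccccc1 | intermediate
11 | ethyl (2R)-2-[(2S)-12-(benzoyloxy)-1-oxododecan-2-yl]-5-oxooxolane-2-carboxylate | O=C(OCCCCCCCCCC[C@H](C=O)[C@@]1(C(=O)OCC)CCC(=O)O1)c1ccccc1 | intermediate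
12 | (2S)-12-(benzoyloxy)-2-[(2R)-2-(ethoxycarbonyl)-5-oxooxolan-2-yl]dodecanoic acid | O=C(OCCCCCCCCCC[C@H](C(=O)O)[C@@]1(C(=O)OCC)CCC(=O)O1)c1ccccc1 | intermediate
13 | trilithium (3R,4S)-3,14-dihydroxytetradecane-1,3,4-tricarboxylate | [Li+].[Li+].[Li+].OCCCCCCCCCC[C@H](C(=O)[O-])[C@@](O)(C(=O)[O-])CCC(=O)[O-] | intermediate
14 | (2R)-2-[(1S)-1-carboxy-11-hydroxyundecyl]-5-oxooxolane-2-carboxylic acid | OCCCCCCCCCC[C@H](C(=O)O)[C@@]1(C(=O)O)CCC(=O)O1 | intermediate
15 | D-malic acid, (2R)-2-hydroxybutanedioic acid | O=C(O)C[C@@H](O)C(=O)O | starting material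
16 | (3R)-2,5-dioxooxolan-3-yl trifluoroacetate | O=C1C[C@@H](OC(=O)C(F)(F)F)C(=O)O1 | intermediate
17 | (2R)-2-[(1S)-1-carboxy-11-{[(2R)-3-carboxy-2-(trifluoroacetoxy)propanoyl]oxy}undecyl]-5-oxooxolane-2-carboxylic acid | O=C(O)C[C@@H](OC(=O)C(F)(F)F)C(=O)OCCCCCCCCCC[C@H](C(=O)O)[C@@]1(C(=O)O)CCC(=O)O1 | intermediate
18 | (2R)-2-[(1S)-1-carboxy-11-{[(2R)-3-carboxy-2-hydroxypropanoyl]oxy}undecyl]-5-oxooxolane-2-carboxylic acid | O=C(O)C[C@@H](O)C(=O)OCCCCCCCCCC[C@H](C(=O)O)[C@@]1(C(=O)O)CCC(=O)O1 | target

Total step count: 9. Longest linear sequence: 8 steps (steps 1–7 and 9; step 8 is a one-step branch from 15).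

Steps most likely to fail

Step 5. Facial selectivity at the ketone may be poor if the acetal and the alkyl chain do not differ enough. At 160 °C the α-carbon may enolise, with loss of configuration or of ethanol, and oxidative cyclisation of an α-branched ketone may be slow. The fallback makes the same two carbon–carbon bonds in one flask at low temperature, with an acetylene dianion in place of ethylene and CO2 in place of CO. It sets out from 7: BrMgC≡CMgBr (from acetylene and two equivalents of EtMgBr, used in excess) in THF at −40 °C should add once to the strongly electrophilic α-keto carbonyl under the same 1,2-induction. CO2 is then passed into the same flask to carboxylate the remaining alkynyl–magnesium terminus, and acidic work-up gives (4S,5S)-15-(benzoyloxy)-5-(diethoxymethyl)-4-(ethoxycarbonyl)-4-hydroxypentadec-2-ynoic acid F1. Hydrogenation (H2, Pd/C, EtOAc) gives (4R,5S)-15-(benzoyloxy)-5-(diethoxymethyl)-4-(ethoxycarbonyl)-4-hydroxypentadecanoic acid F2, which lactonises with catalytic PPTS in toluene at 50 °C and comes back to the route at 10.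

Step 9. Acyl transfer to the free carboxyl groups (mixed anhydrides, oligomers), opening of the anhydride at the wrong carbonyl, and loss of material while purifying a very polar triacid are the concerns. The fallback sets out from 14 and masks the two acids first. BnBr and KHCO3 in DMF alkylate only the carboxylates and give benzyl (2R)-2-[(2S)-1-(benzyloxy)-12-hydroxy-1-oxododecan-2-yl]-5-oxooxolane-2-carboxylate F4. Acylation of its alcohol with 16 in THF gives (3R)-4-{[(11S)-12-(benzyloxy)-11-[(2R)-2-(benzyloxycarbonyl)-5-oxooxolan-2-yl]-12-oxododecyl]oxy}-4-oxo-3-(trifluoroacetoxy)butanoic acid F5. Aqueous work-up converts F5 into (3R)-4-{[(11S)-12-(benzyloxy)-11-[(2R)-2-(benzyloxycarbonyl)-5-oxooxolan-2-yl]-12-oxododecyl]oxy}-3-hydroxy-4-oxobutanoic acid F6, a mono-acid that can be freed of any regioisomer on silica. Hydrogenolysis (H2, Pd/C, EtOAc) removes both benzyl esters under neutral conditions and arrives at 18.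

Step 6. While the free aldehyde is exposed, the α-carbon may epimerise, or β-elimination of the lactone oxygen may open the ring. The fallback avoids the aldehyde and sets out from 10: ozone in EtOAc at −78 °C should oxidise the acetal C–H directly to the ester (ozonolysis of an acetal), giving ethyl (2R)-2-[(2S)-12-(benzoyloxy)-1-ethoxy-1-oxododecan-2-yl]-5-oxooxolane-2-carboxylate F3. F3 is saponified with LiOH in THF/H2O and acidified with HCl exactly as in step 7; it passes through 13 and comes back to the route at 14.

Further compounds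
F1 | step 5 | (4S,5S)-15-(benzoyloxy)-5-(diethoxymethyl)-4-(ethoxycarbonyl)-4-hydroxypentadec-2-ynoic acid | O=C(OCCCCCCCCCC[C@H](C(OCC)OCC)[C@@](O)(C(=O)OCC)C#CC(=O)O)c1ccccc1
F2 | step 5 | (4R,5S)-15-(benzoyloxy)-5-(diethoxymethyl)-4-(ethoxycarbonyl)-4-hydroxypentadecanoic acid | O=C(OCCCCCCCCCC[C@H](C(OCC)OCC)[C@@](O)(C(=O)OCC)CCC(=O)O)c1ccccc1
F3 | step 6 | ethyl (2R)-2-[(2S)-12-(benzoyloxy)-1-ethoxy-1-oxododecan-2-yl]-5-oxooxolane-2-carboxylate | O=C(OCCCCCCCCCC[C@H](C(=O)OCC)[C@@]1(C(=O)OCC)CCC(=O)O1)c1ccccc1
F4 | step 9 | benzyl (2R)-2-[(2S)-1-(benzyloxy)-12-hydroxy-1-oxododecan-2-yl]-5-oxooxolane-2-carboxylate | OCCCCCCCCCC[C@H](C(=O)OCc1ccccc1)[C@@]1(C(=O)OCc2ccccc2)CCC(=O)O1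
F5 | step 9 | (3R)-4-{[(11S)-12-(benzyloxy)-11-[(2R)-2-(benzyloxycarbonyl)-5-oxooxolan-2-yl]-12-oxododecyl]oxy}-4-oxo-3-(trifluoroacetoxy)butanoic acid | O=C(O)C[C@@H](OC(=O)C(F)(F)F)C(=O)OCCCCCCCCCC[C@H](C(=O)OCc1ccccc1)[C@@]1(C(=O)OCc2ccccc2)CCC(=O)O1
F6 | step 9 | (3R)-4-{[(11S)-12-(benzyloxy)-11-[(2R)-2-(benzyloxycarbonyl)-5-oxooxolan-2-yl]-12-oxododecyl]oxy}-3-hydroxy-4-oxobutanoic acid | O=C(O)C[C@@H](O)C(=O)OCCCCCCCCCC[C@H](C(=O)OCc1ccccc1)[C@@]1(C(=O)OCc2ccccc2)CCC(=O)O1
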